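**Remark on the chemistry (assumption):** compounds 1, 3 and 6 are taken as purchased. Flavone numbering (O1, C2–C4, C4a, C5–C8, C8a; ring B primed) is used for the target and, by anticipation, for its precursors. The 4'-oxygen is carried as a pivalate, not as a silyl ether, because an aryl silyl ether para to the conjugated carbonyl could be lost in the acidic oxidation or under carbonate, exposing the 4'-phenoxide to methylation.

## Analysis of the target

Compound 15 is a flavonol: ring A is fused to the γ-pyranone ring C, a 4-hydroxy-3-methoxyphenyl ring B sits at C2, and C3 carries a free enolic hydroxyl. Ring A has three different oxygens on adjacent carbons: a free 5-OH hydrogen-bonded to the C4 carbonyl, a prenyl ether at C7 and a methyl ether at C8. There is no stereocentre, so the problem is one of regiochemistry and chemoselectivity. The prenyl ether excludes hydrogenolysis, strong Brønsted or Lewis acids and electrophilic oxygen-transfer reagents late in the route; the 3-hydroxyflavone enol is sensitive to base in air. The hard part is ring A: the usual flavone syntheses close ring C through a phenol oxygen of ring A and so need an acetophenone with four differently substituted oxygens, two of them ortho to the ketone and able to close either way. The strategy rests on the fact that O5 and O8 are para to each other: C5 and C8 are the carbonyl carbons of a 1,4-benzoquinone, C4a is the quinone carbon bearing the acyl group C4, and C8a is the CH next to it. Ring A is therefore a 2-acyl-5-prenyloxy-1,4-benzoquinone in disguise, whose most electrophilic carbon is C8a, so O1–C8a can be made by adding the enol oxygen of the C2–C3–C4 chain to that carbon. Ring A then needs only three oxygens, and the acyl group, not a phenol, decides where ring C closes.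

## Retrosynthetic reasoning

**15 to 14.** The last disconnection removes the benzoate on O3 and the pivalate on O4' of 14. Esters are chosen because both leave in one base-mediated methanolysis that does not touch the prenyl ether, the methyl ethers or the chelated 5-OH. The forward step must cleave an enol ester and a hindered aryl ester without exposing the flavonol to oxygen.

**14 to 13.** The O8–CH3 bond is cut. The ring closure delivers O5 and O8 as a free hydroquinone, so the 8-methyl group must be put back. This is acceptable because the two hydroxyls of 13 differ strongly: the 5-OH is locked to the C4 carbonyl, the 8-OH is an ordinary phenol. The forward step must alkylate one phenoxide beside a chelated phenol and two esters.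

**13 to 10 (through 12 and 11).** The O1–C8a bond is cut at a carbon that carries hydrogen in the precursor. Cutting here means ring A of 10 carries no oxygen at the ring-closing carbon and only one ortho oxygen, so the closure cannot run the wrong way through a second phenol. In the forward direction a one-electron oxidant turns the para-dimethoxy pair of 10 into acylquinone 11. The enol oxygen of the side chain adds to the quinone carbon next to the acyl group, and rearomatisation gives the 5,8-hydroquinone 13. The over-oxidised form, flavone-5,8-quinone 12, is returned to 13 by a reductive wash.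

**10 to 9.** The C3–O bond is cut. The central carbon of the 1,3-diketone 9 is its most nucleophilic position, so an electrophilic acyloxy transfer places the future 3-oxygen there as a benzoate, which also protects it to the end.

**9 to 5 and 8.** The bond between the central carbon and the ring B carbonyl (the future C2–C3 bond) is cut. This divides the molecule into two aromatic halves of similar size; the forward reaction is a crossed Claisen acylation of the enolate of ketone 5 with acid chloride 8.

**5 to 4, 4 to 2 and 3, 2 to 1.** The two methyl ethers of 5 are removed to give hydroquinone 4, the prenyl ether is cut to 2 and prenyl bromide 3, and the acetyl group of 2 is traced to the triacetate 1. The order is dictated by acidity: the 4-OH of 2, para to the ketone, is alkylated first, and the two remaining hydroxyls are then methylated together.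

**8 to 7 to 6.** The acid chloride comes from acid 7, and 7 from vanillic acid 6 by acylation of the phenol.

## Alternatives that were turned down

**Alternative 1:** The cuts are C4a–C4 and C4–C3, so the C4 carbonyl enters as a one-carbon unit between the two aromatic halves. The ring A aryl iodide A1 and the ring B α-(methoxymethoxy) ketone A2 would be joined by a palladium-catalysed carbonylative α-arylation to the 2-alkoxy-1,3-diketone A3. Cleavage of the ring A acetal and cyclodehydration through that phenol oxygen would then close ring C.
- For it: the union is convergent and forms two C–C bonds at once. Ring A arrives with its 8-methoxy group and all oxygens at the final oxidation level, and the ring closure is the classical, unambiguous one. On this point it is stronger than the chosen route, which needs a selective methylation after an oxidative closure.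
- Against it for 15: A1 is a hexasubstituted benzene with four differently protected oxygens and needs several steps of its own. The iodide lies between two ortho alkoxy groups, so insertion and acyl transfer are slow and direct arylation or reduction compete. The benzyl ethers can only be removed by hydrogenolysis or Lewis acids, which the prenyl ether does not survive, so the prenyl group would have to be placed at O7 after debenzylation, beside free 5- and 4'-hydroxyls. Acid is needed twice.
- Comparison: the chosen strategy gives up the preset oxygen pattern. In exchange it starts from the three-oxygen ring of 1, carries the prenyl ether from step 2, needs no transition-metal step and is shorter.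

**Alternative 2:** Ring C is kept and ring A is cut at C4a–C5, C5–C6 and C7–C8, so ring A is built last on a finished pyranone. The α-methoxy acid chloride A4, attached to the pyranone carbon that becomes C8a, would be dehydrochlorinated by an amine base to a ketene. A [2+2] cycloaddition with silyloxyalkyne A5 forms C5–C6 and C7–C8; four-electron opening of the cyclobutenone and six-electron electrocyclisation onto the C4a=C8a bond form C4a–C5; tautomerisation gives A6 (a benzannulation of the Danheiser type).
- For it: the ketene carbonyl becomes the free 5-OH, the silyl ether marks O7 and the methoxy group is at C8 from the start. Ring A is produced in one operation with its three oxygens differentiated and without an oxidant. The endgame (desilylation, alkylation of the only free non-chelated hydroxyl with 3, ester cleavage) is cleaner than that of the chosen route, and on regiochemical certainty this plan is stronger.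
- Against it: A4 is a fully substituted 4-pyranone with aryl, acyloxy and α-alkoxyacetyl chloride groups, and no short preparation is apparent. Alkoxyketenes dimerise easily. The electrocyclisation must use the double bond of a vinylogous ester, which is less available than a simple vinyl or aryl π-bond. A5 is a sensitive reagent that must be made.
- Comparison: the benzannulation is short but the access to A4 outweighs it. The chosen strategy has the opposite balance: precursor 10 is available in seven routine steps, at the price of a late selective methylation.

**Alternative 3:** The cut is C4–C4a, with O1–C8a already present in an enol ether. The (E)-3-aryloxyacrylic acid A7, whose carboxyl group is cis to the ring A oxygen, would be activated as a mixed anhydride. The acyl carbon would attack the free ortho carbon of the ring A ether in an intramolecular Friedel–Crafts acylation to give A8.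
- For it: the attacked carbon is ortho to O1, ortho to one benzyloxy group and para to the other, so the substitution is electronically ideal. The 8-methoxy group is carried in. After closure, hydrogenolysis would free O5 and O7, and only the non-chelated 7-OH would take the prenyl group. That late selectivity is better defined than the O8-methylation of the chosen route.
- Against it: A7 is a tetrasubstituted alkene with oxygen on both carbons, and its geometry must be controlled; the wrong isomer puts ring B next to the acylating carbon and would give an indenone. Its ring A part is a phenol with four differentiated oxygens, which is the burden the chosen route avoids. The acidic step risks transfer or loss of the enol pivalate. Debenzylation, prenylation and ester cleavage add three steps after the key step.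
- Comparison: the chosen strategy has the less conventional ring closure but a much simpler precursor and a shorter sequence, and it never needs a benzyl ether beside the prenyl group.

Key step: step 8

## Route

Step 1
Reactants: 1 1,2,4-triacetoxybenzene
Product: 2 1-(2,4,5-trihydroxyphenyl)ethanone
Conditions: BF3·OEt2, AcOH, 90 °C; then H2O, 60 °C
Reagents that add atoms: acetic acid, CC(=O)O (acyl source in exchange with the acetate groups of 1)
Why: Fries rearrangement and Friedel–Crafts acylation under a boron Lewis acid; the acyl group should enter the one ring carbon that is para to one oxygen and ortho to another, giving the chelated ortho-hydroxy ketone, and the aqueous heating cleaves the remaining acetates and the boron chelate.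

Step 2
Reactants: 2 1-(2,4,5-trihydroxyphenyl)ethanone; 3 prenyl bromide (1-bromo-3-methylbut-2-ene)
Product: 4 1-[2,5-dihydroxy-4-(3-methylbut-2-enyloxy)phenyl]ethanone
Conditions: KHCO3 (1.2 equiv), DMF, 40 °C, argon
Reagents that add atoms: none
Why: Williamson etherification under acidity control: the 4-OH is para to the acetyl group and is the most acidic hydroxyl, the 2-OH is tied up in a hydrogen bond to the carbonyl and the 5-OH is only meta to it, so hydrogencarbonate should form essentially the 4-phenoxide alone. Once O4 is alkylated the remaining hydroxyls are too weakly acidic for this base, which should stop the reaction at the monoether.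

Step 3
Reactants: 4 1-[2,5-dihydroxy-4-(3-methylbut-2-enyloxy)phenyl]ethanone
Product: 5 1-[2,5-dimethoxy-4-(3-methylbut-2-enyloxy)phenyl]ethanone
Conditions: MeI (4 equiv), K2CO3 (4 equiv), DMF, 40 °C, argon
Reagents that add atoms: methyl iodide, CI
Why: Exhaustive Williamson methylation; the polar solvent and excess reagent are needed for the chelated 2-OH, the prenyl ether is inert to base, and argon keeps the hydroquinone from oxidising before it is capped.

Step 4
Reactants: 6 vanillic acid (4-hydroxy-3-methoxybenzoic acid)
Product: 7 3-methoxy-4-(pivaloyloxy)benzoic acid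
Conditions: pivaloyl chloride (1.1 equiv), aq. NaOH (2.2 equiv), THF–H2O, 0 °C; then aq. HCl
Reagents that add atoms: pivaloyl chloride, CC(C)(C)C(=O)Cl
Why: Schotten–Baumann acylation of the phenoxide; any mixed anhydride formed at the carboxylate is hydrolysed in the aqueous medium, and acidification returns the free acid.

Step 5
Reactants: 7 3-methoxy-4-(pivaloyloxy)benzoic acid
Product: 8 3-methoxy-4-(pivaloyloxy)benzoyl chloride
Conditions: (COCl)2, DMF (cat.), CH2Cl2, 0 °C to rt
Reagents that add atoms: oxalyl chloride, O=C(Cl)C(=O)Cl
Why: Acid chloride formation through the chloroiminium species from DMF; the hindered aryl pivalate is inert and all by-products are volatile.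

Step 6
Reactants: 5 1-[2,5-dimethoxy-4-(3-methylbut-2-enyloxy)phenyl]ethanone; 8 3-methoxy-4-(pivaloyloxy)benzoyl chloride
Product: 9 1-[2,5-dimethoxy-4-(3-methylbut-2-enyloxy)phenyl]-3-[3-methoxy-4-(pivaloyloxy)phenyl]propane-1,3-dione
Conditions: LiN(SiMe3)2 (2.2 equiv), THF, −78 °C; then 8, −78 to −20 °C; aq. NH4Cl
Reagents that add atoms: none
Why: Crossed Claisen condensation (C-acylation of the lithium enolate of an aryl methyl ketone by an acid chloride); the second equivalent of base deprotonates the diketone as it forms and so prevents a second acylation. At −78 °C the acid chloride should react far faster than the hindered pivalate.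

Step 7
Reactants: 9 1-[2,5-dimethoxy-4-(3-methylbut-2-enyloxy)phenyl]-3-[3-methoxy-4-(pivaloyloxy)phenyl]propane-1,3-dione
Product: 10 2-(benzoyloxy)-1-[2,5-dimethoxy-4-(3-methylbut-2-enyloxy)phenyl]-3-[3-methoxy-4-(pivaloyloxy)phenyl]propane-1,3-dione (racemic)
Conditions: NaH (1.05 equiv), THF, 0 °C; then (PhCO2)2 (1.05 equiv), 0 °C to rt
Reagents that add atoms: dibenzoyl peroxide, O=C(OOC(=O)c1ccccc1)c1ccccc1
Why: Electrophilic α-benzoyloxylation: the central carbon of the sodium diketonate attacks the O–O bond of the diacyl peroxide in an SN2 manner, a known reaction of 1,3-dicarbonyl enolates. The new stereocentre is formed racemic and needs no control because it becomes the sp2 carbon C3 in step 8.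

Step 8
Reactants: 10 2-(benzoyloxy)-1-[2,5-dimethoxy-4-(3-methylbut-2-enyloxy)phenyl]-3-[3-methoxy-4-(pivaloyloxy)phenyl]propane-1,3-dione
Product: 13 3-(benzoyloxy)-5,8-dihydroxy-2-[3-methoxy-4-(pivaloyloxy)phenyl]-7-(3-methylbut-2-enyloxy)chromen-4-one, via acylquinone 11 (not isolated), via flavone-5,8-quinone 12 (not isolated)
Conditions: (NH4)2Ce(NO3)6 (4.2 equiv), MeCN–H2O (3:1), 0 °C to rt; then aq. Na2S2O4, EtOAc, rt
Reagents that add atoms: water, O
Why: Tetravalent cerium removes an electron from the trialkoxyarene of 10, water adds to the two methoxy-bearing carbons that stand para to each other and two molecules of methanol leave, giving the 2-acyl-5-prenyloxy-1,4-benzoquinone 11 (oxidative demethylation, quinone oxygens from water). In the acidic medium the side chain of 11 enolises toward ring B and the enol oxygen adds to the quinone carbon next to the acyl group, which is the β-carbon of both the ring enone and the exocyclic ketone; this 6-endo-trig oxa-Michael addition forms O1–C8a and closes ring C, and tautomerisation rearomatises ring A to the 5,8-hydroquinone 13. Because 13 is more easily oxidised than 10 and would otherwise exchange electrons with unreacted 11, the oxidant is used in excess so that all cyclised material collects as flavone-5,8-quinone 12, which the dithionite wash reduces back to 13 once 11 has been consumed. The closest known reaction type is the oxidative demethylation of 2,5-dimethoxyaryl ketones to acylquinones followed by intramolecular oxa-Michael addition of a tethered hydroxyl group, as used for 1,4-dioxygenated xanthones; here the nucleophile is the enol of a 1,3-diketone. No stereocentre is formed and the racemic carbon of 10 is erased. The site of ring closure is fixed by reach (the central carbon or the other enol oxygen could only form a four-membered ring) and by electronics (the other quinone CH is the α-carbon of the prenyloxy enone). The step needs water, not the chain oxygen, to capture the radical cation at the methoxy carbon ortho to the ketone; the 2-benzoyloxy group keeps the chain largely in its non-nucleophilic keto form and water is in large excess. The prenyl olefin and the acyloxy-substituted ring B are much harder to oxidise than the trialkoxyarene and should survive at 0 °C.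

Step 9
Reactants: 13 3-(benzoyloxy)-5,8-dihydroxy-2-[3-methoxy-4-(pivaloyloxy)phenyl]-7-(3-methylbut-2-enyloxy)chromen-4-one
Product: 14 3-(benzoyloxy)-5-hydroxy-8-methoxy-2-[3-methoxy-4-(pivaloyloxy)phenyl]-7-(3-methylbut-2-enyloxy)chromen-4-one
Conditions: MeI (1.5 equiv), K2CO3 (1.1 equiv), acetone, rt, argon
Reagents that add atoms: methyl iodide, CI
Why: Chelation-controlled Williamson methylation: the 5-OH is hydrogen-bonded to the C4 carbonyl and is much less acidic and nucleophilic than the free 8-OH, so one equivalent of carbonate should give only the 8-phenoxide, the classical partial methylation of 5,8-dihydroxyflavones. Anhydrous acetone leaves the two esters intact and argon protects the hydroquinone monoanion.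

Step 10
Reactants: 14 3-(benzoyloxy)-5-hydroxy-8-methoxy-2-[3-methoxy-4-(pivaloyloxy)phenyl]-7-(3-methylbut-2-enyloxy)chromen-4-one
Product: 15 3,5-dihydroxy-2-(4-hydroxy-3-methoxyphenyl)-8-methoxy-7-(3-methylbut-2-enyloxy)chromen-4-one
Conditions: K2CO3 (3 equiv), MeOH–THF (degassed), rt to 40 °C, argon; then dilute HCl to pH 4
Reagents that add atoms: none
Why: Base-mediated transesterification with methanol: the enol benzoate at O3 is an activated ester and should go quickly, the aryl pivalate more slowly but helped by the conjugated, electron-poor phenoxide leaving group. The prenyl and methyl ethers are inert to these conditions, and exclusion of air protects the 3-hydroxyflavone.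

## Compound list

1 | 1,2,4-triacetoxybenzene | CC(=O)Oc1ccc(OC(C)=O)c(OC(C)=O)c1 | starting material
2 | 1-(2,4,5-trihydroxyphenyl)ethanone | CC(=O)c1cc(O)c(O)cc1O | intermediate
3 | prenyl bromide (1-bromo-3-methylbut-2-ene) | CC(C)=CCBr | starting material
4 | 1-[2,5-dihydroxy-4-(3-methylbut-2-enyloxy)phenyl]ethanone | CC(=O)c1cc(O)c(OCC=C(C)C)cc1O | intermediate
5 | 1-[2,5-dimethoxy-4-(3-methylbut-2-enyloxy)phenyl]ethanone | CC(=O)c1cc(OC)c(OCC=C(C)C)cc1OC | intermediate
6 | vanillic acid (4-hydroxy-3-methoxybenzoic acid) | COc1cc(C(=O)O)ccc1O | starting material
7 | 3-methoxy-4-(pivaloyloxy)benzoic acid | COc1cc(C(=O)O)ccc1OC(=O)C(C)(C)C | intermediate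
8 | 3-methoxy-4-(pivaloyloxy)benzoyl chloride | COc1cc(C(=O)Cl)ccc1OC(=O)C(C)(C)C | intermediate
9 | 1-[2,5-dimethoxy-4-(3-methylbut-2-enyloxy)phenyl]-3-[3-methoxy-4-(pivaloyloxy)phenyl]propane-1,3-dione | COc1cc(C(=O)CC(=O)c2cc(OC)c(OCC=C(C)C)cc2OC)ccc1OC(=O)C(C)(C)C | intermediate
10 | 2-(benzoyloxy)-1-[2,5-dimethoxy-4-(3-methylbut-2-enyloxy)phenyl]-3-[3-methoxy-4-(pivaloyloxy)phenyl]propane-1,3-dione (racemic, enolisable centre) | COc1cc(C(=O)C(OC(=O)c2ccccc2)C(=O)c2cc(OC)c(OCC=C(C)C)cc2OC)ccc1OC(=O)C(C)(C)C | intermediate
11 | 2-{2-(benzoyloxy)-3-[3-methoxy-4-(pivaloyloxy)phenyl]-3-oxopropanoyl}-5-(3-methylbut-2-enyloxy)-1,4-benzoquinone (racemic) | COc1cc(C(=O)C(OC(=O)c2ccccc2)C(=O)C2=CC(=O)C(OCC=C(C)C)=CC2=O)ccc1OC(=O)C(C)(C)C | intermediate (not isolated)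
12 | 3-(benzoyloxy)-2-[3-methoxy-4-(pivaloyloxy)phenyl]-7-(3-methylbut-2-enyloxy)chromene-4,5,8-trione | COc1cc(C2=C(OC(=O)c3ccccc3)C(=O)C3=C(O2)C(=O)C(OCC=C(C)C)=CC3=O)ccc1OC(=O)C(C)(C)C | intermediate (not isolated)
13 | 3-(benzoyloxy)-5,8-dihydroxy-2-[3-methoxy-4-(pivaloyloxy)phenyl]-7-(3-methylbut-2-enyloxy)chromen-4-one | COc1cc(-c2oc3c(O)c(OCC=C(C)C)cc(O)c3c(=O)c2OC(=O)c2ccccc2)ccc1OC(=O)C(C)(C)C | intermediate
14 | 3-(benzoyloxy)-5-hydroxy-8-methoxy-2-[3-methoxy-4-(pivaloyloxy)phenyl]-7-(3-methylbut-2-enyloxy)chromen-4-one | COc1cc(-c2oc3c(OC)c(OCC=C(C)C)cc(O)c3c(=O)c2OC(=O)c2ccccc2)ccc1OC(=O)C(C)(C)C | intermediate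
15 | 3,5-dihydroxy-2-(4-hydroxy-3-methoxyphenyl)-8-methoxy-7-(3-methylbut-2-enyloxy)chromen-4-one | COc1cc(-c2oc3c(OC)c(OCC=C(C)C)cc(O)c3c(=O)c2O)ccc1O | target

## Step count and risks

Total step count: 10. Longest linear sequence: 8 steps (1 → 2 → 4 → 5 → 9 → 10 → 13 → 14 → 15; steps 1, 2, 3, 6, 7, 8, 9, 10). The ring B branch (steps 4 and 5) joins at step 6.

**Step 8 (key step).** Three things can go wrong.
- The arene radical cation may be captured at the methoxy carbon ortho to the ketone by the chain oxygen instead of by water. This ipso substitution loses one methanol and closes the ring through the wrong carbon, into the 6-methoxy series.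
- The excess oxidant may attack the prenyl olefin.
- If enol addition is slow, acylquinone 11 is still present at the reductive wash, is reduced to the acylhydroquinone and then closes the classical way.

Fallback: reach 11 from a free hydroquinone with a neutral two-electron oxidant, so that no radical cation and no nitrate-acid medium is involved. The sequence sets out from 4.
- Silylation of both hydroxyls (triisopropylsilyl triflate, 2,6-lutidine, CH2Cl2) gives 1-[4-(3-methylbut-2-enyloxy)-2,5-bis(triisopropylsilyloxy)phenyl]ethanone F1.
- Claisen acylation with 8 as in step 6 gives 1-[4-(3-methylbut-2-enyloxy)-2,5-bis(triisopropylsilyloxy)phenyl]-3-[3-methoxy-4-(pivaloyloxy)phenyl]propane-1,3-dione F2.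
- Benzoyloxylation as in step 7 gives the 2-benzoyloxy derivative F3.
- Desilylation with HF·pyridine in THF at 0 °C gives 2-(benzoyloxy)-1-[2,5-dihydroxy-4-(3-methylbut-2-enyloxy)phenyl]-3-[3-methoxy-4-(pivaloyloxy)phenyl]propane-1,3-dione F4.
- F4 is oxidised at once with excess Ag2O (Na2SO4, CH2Cl2), the classical preparation of acylquinones from acylhydroquinones.

The sequence rejoins the route at 11, which closes through 12 to 13 after the same dithionite wash.

**Step 9.** The monoanion of the hydroquinone may be oxidised back to quinone 12 by traces of air. Excess base may break the 5-OH hydrogen bond and lead to a second alkylation. The 8-phenoxide may take the benzoyl group from O3 of another molecule.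

Fallback: from 13, methylate without forming a phenoxide by a Mitsunobu reaction (MeOH, PPh3, diisopropyl azodicarboxylate, THF, 0 °C). Only the non-chelated, more acidic 8-OH is engaged, and the product is 14 directly (no new compound, F0).

**Step 7.** The diketonate may attack a carbonyl carbon of the peroxide (C-benzoylation) instead of the O–O bond. The crowded product may fragment by retro-Claisen cleavage under base. The peroxide may homolyse, with radical addition to the prenyl olefin.

Fallback: from 9, separate C–O bond formation from acylation. Hydroxylation of the sodium enolate with 2-(phenylsulfonyl)-3-phenyloxaziridine (THF, −78 °C), an oxidant that does not epoxidise the olefin, gives 2-hydroxy-1-[2,5-dimethoxy-4-(3-methylbut-2-enyloxy)phenyl]-3-[3-methoxy-4-(pivaloyloxy)phenyl]propane-1,3-dione F5. Benzoyl chloride and pyridine in CH2Cl2 at 0 °C then give 10.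

**Step 2.** A second alkylation at O5 may occur, or the electron-rich triol may be oxidised under base before it is alkylated.

Fallback: avoid differentiating three hydroxyls by starting from a ring with the methyl ethers in place. The sequence sets out from 3 and purchased 2,5-dimethoxyphenol F6.
- Bromination para to the hydroxyl (N-bromosuccinimide, MeCN, 0 °C) gives 4-bromo-2,5-dimethoxyphenol F7.
- Alkylation with 3 (K2CO3, acetone) gives 1-bromo-2,5-dimethoxy-4-(3-methylbut-2-enyloxy)benzene F8.
- Bromine–lithium exchange (n-BuLi, THF, −78 °C) and acylation with N-methoxy-N-methylacetamide give 5.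

The sequence rejoins the route at 5 and replaces steps 1 to 3.

## Further compounds

F1 | step 8 | 1-[4-(3-methylbut-2-enyloxy)-2,5-bis(triisopropylsilyloxy)phenyl]ethanone | CC(=O)c1cc(O[Si](C(C)C)(C(C)C)C(C)C)c(OCC=C(C)C)cc1O[Si](C(C)C)(C(C)C)C(C)C
F2 | step 8 | 1-[4-(3-methylbut-2-enyloxy)-2,5-bis(triisopropylsilyloxy)phenyl]-3-[3-methoxy-4-(pivaloyloxy)phenyl]propane-1,3-dione | COc1cc(C(=O)CC(=O)c2cc(O[Si](C(C)C)(C(C)C)C(C)C)c(OCC=C(C)C)cc2O[Si](C(C)C)(C(C)C)C(C)C)ccc1OC(=O)C(C)(C)C
F3 | step 8 | 2-(benzoyloxy)-1-[4-(3-methylbut-2-enyloxy)-2,5-bis(triisopropylsilyloxy)phenyl]-3-[3-methoxy-4-(pivaloyloxy)phenyl]propane-1,3-dione (racemic) | COc1cc(C(=O)C(OC(=O)c2ccccc2)C(=O)c2cc(O[Si](C(C)C)(C(C)C)C(C)C)c(OCC=C(C)C)cc2O[Si](C(C)C)(C(C)C)C(C)C)ccc1OC(=O)C(C)(C)C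
F4 | step 8 | 2-(benzoyloxy)-1-[2,5-dihydroxy-4-(3-methylbut-2-enyloxy)phenyl]-3-[3-methoxy-4-(pivaloyloxy)phenyl]propane-1,3-dione (racemic) | COc1cc(C(=O)C(OC(=O)c2ccccc2)C(=O)c2cc(O)c(OCC=C(C)C)cc2O)ccc1OC(=O)C(C)(C)C
F0 | step 9 | none | none
F5 | step 7 | 2-hydroxy-1-[2,5-dimethoxy-4-(3-methylbut-2-enyloxy)phenyl]-3-[3-methoxy-4-(pivaloyloxy)phenyl]propane-1,3-dione (racemic) | COc1cc(C(=O)C(O)C(=O)c2cc(OC)c(OCC=C(C)C)cc2OC)ccc1OC(=O)C(C)(C)C
F6 | step 2 | 2,5-dimethoxyphenol | COc1ccc(OC)c(O)c1
F7 | step 2 | 4-bromo-2,5-dimethoxyphenol | COc1cc(O)c(OC)cc1Br
F8 | step 2 | 1-bromo-2,5-dimethoxy-4-(3-methylbut-2-enyloxy)benzene | COc1cc(OCC=C(C)C)c(OC)cc1Br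
A1 | alternative 1 | 1,5-bis(benzyloxy)-2-iodo-4-methoxy-3-(methoxymethoxy)benzene | COCOc1c(OC)c(OCc2ccccc2)cc(OCc2ccccc2)c1I
A2 | alternative 1 | 1-[4-(benzyloxy)-3-methoxyphenyl]-2-(methoxymethoxy)ethanone | COCOCC(=O)c1ccc(OCc2ccccc2)c(OC)c1
A3 | alternative 1 | 1-[4,6-bis(benzyloxy)-3-methoxy-2-(methoxymethoxy)phenyl]-3-[4-(benzyloxy)-3-methoxyphenyl]-2-(methoxymethoxy)propane-1,3-dione (racemic) | COCOc1c(OC)c(OCc2ccccc2)cc(OCc2ccccc2)c1C(=O)C(OCOC)C(=O)c1ccc(OCc2ccccc2)c(OC)c1
A4 | alternative 2 | 2-methoxy-2-{6-[3-methoxy-4-(pivaloyloxy)phenyl]-4-oxo-5-(pivaloyloxy)-4H-pyran-2-yl}acetyl chloride (racemic) | COC(C(=O)Cl)c1cc(=O)c(OC(=O)C(C)(C)C)c(-c2ccc(OC(=O)C(C)(C)C)c(OC)c2)o1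
A5 | alternative 2 | (triisopropylsilyloxy)acetylene | C#CO[Si](C(C)C)(C(C)C)C(C)C
A6 | alternative 2 | 5-hydroxy-8-methoxy-2-[3-methoxy-4-(pivaloyloxy)phenyl]-3-(pivaloyloxy)-7-(triisopropylsilyloxy)chromen-4-one | COc1cc(-c2oc3c(OC)c(O[Si](C(C)C)(C(C)C)C(C)C)cc(O)c3c(=O)c2OC(=O)C(C)(C)C)ccc1OC(=O)C(C)(C)C
A7 | alternative 3 | (E)-3-[3,5-bis(benzyloxy)-2-methoxyphenoxy]-3-[3-methoxy-4-(pivaloyloxy)phenyl]-2-(pivaloyloxy)prop-2-enoic acid | OC(=O)/C(OC(=O)C(C)(C)C)=C(\Oc1cc(OCc2ccccc2)cc(OCc2ccccc2)c1OC)c1ccc(OC(=O)C(C)(C)C)c(OC)c1
A8 | alternative 3 | 5,7-bis(benzyloxy)-8-methoxy-2-[3-methoxy-4-(pivaloyloxy)phenyl]-3-(pivaloyloxy)chromen-4-one | COc1cc(-c2oc3c(OC)c(OCc4ccccc4)cc(OCc4ccccc4)c3c(=O)c2OC(=O)C(C)(C)C)ccc1OC(=O)C(C)(C)C
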